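## Retrosynthetic overview
1. The target comes from a cis-fused 6a-aroyl-4-aryl-furo[3,4-c]furan-1-one. Its lactone C=O is a sacrificial tether carbon: saponification and decarboxylation free the CH2OH and put H on C3, and base equilibration then gives the 3,4-trans ketone.
2. The bicycle comes from an acyclic epoxy β-keto ester plus CH2Br2 in one flask. The γ-lactone ring closes first (enolate carbon opens the epoxide) and the oxolane ring closes second (O–CH2–C bridging).
3. The epoxy β-keto ester comes from the (2S,3S)-epoxy alcohol and ethyl 3,4,5-trimethoxybenzoylacetate.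
4. The epoxy alcohol comes from Sharpless epoxidation of (E)-3,4,5-trimethoxycinnamyl alcohol, itself made from methyl 3,4,5-trimethoxycinnamate.
5. Stereochemistry: the epoxidation sets C5 (retained) and C4 (one inversion, which turns the trans-epoxide into the 4,5-cis oxolane). C3 is set thermodynamically.

Assumption: methyl (E)-3,4,5-trimethoxycinnamate and ethyl 3,4,5-trimethoxybenzoylacetate are taken as catalogue chemicals. Oxolane locants follow the name of compound 11.

## Route

Step 1
Reactants: 1 methyl (E)-3-(3,4,5-trimethoxyphenyl)prop-2-enoate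
Product: 2 (E)-3-(3,4,5-trimethoxyphenyl)prop-2-en-1-ol
Conditions: i-Bu2AlH (2.3 equiv), CH2Cl2, −78 → 0 °C; aq. potassium sodium tartrate
Reagents that add atoms: none
Why: 1,2-selective hydride reduction of an enoate with i-Bu2AlH leaves the E-alkene and the aryl methyl ethers untouched, and no stereocentre is formed.

Step 2
Reactants: 2 (E)-3-(3,4,5-trimethoxyphenyl)prop-2-en-1-ol
Product: 3 [(2S,3S)-3-(3,4,5-trimethoxyphenyl)oxiran-2-yl]methanol
Conditions: Ti(OiPr)4 (10 mol %), L-(+)-DIPT (12 mol %), t-BuOOH (2 equiv, decane), 4 Å MS, CH2Cl2, −20 °C; aq. NaOH/NaCl work-up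
Reagents that add atoms: tert-butyl hydroperoxide, CC(C)(C)OO
Why: Sharpless asymmetric epoxidation with the L-(+)-tartrate delivers oxygen to the face of the E-allylic alcohol that gives the (2S,3S)-trans-epoxide, fixing both carbons that become C5 and C4 of the oxolane, and the 3,4,5-trimethoxyphenyl group is a weak enough cation stabiliser for the epoxide to survive.

Step 3
Reactants: 3 [(2S,3S)-3-(3,4,5-trimethoxyphenyl)oxiran-2-yl]methanol; 4 ethyl 3-oxo-3-(3,4,5-trimethoxyphenyl)propanoate
Product: 5 [(2S,3S)-3-(3,4,5-trimethoxyphenyl)oxiran-2-yl]methyl 3-oxo-3-(3,4,5-trimethoxyphenyl)propanoate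
Conditions: DMAP (0.2 equiv), toluene, reflux, 4 Å MS in a Soxhlet head (removes EtOH)
Reagents that add atoms: none
Why: DMAP-catalysed transesterification of a β-keto ester acylates the primary alcohol under essentially neutral conditions, so neither epoxide stereocentre is touched.

Step 4
Reactants: 5 [(2S,3S)-3-(3,4,5-trimethoxyphenyl)oxiran-2-yl]methyl 3-oxo-3-(3,4,5-trimethoxyphenyl)propanoate
Product: 8 (3aR,4R,6aR)-6a-(3,4,5-trimethoxybenzoyl)-4-(3,4,5-trimethoxyphenyl)tetrahydro-1H,3H-furo[3,4-c]furan-1-one, via hydroxy keto lactone 6 (not isolated), via bromomethyl ether 7 (not isolated)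
Conditions: NaH (2.3 equiv), THF/DMPU 5:1 (0.02 M), 0 → 55 °C; then CH2Br2 (1.5 equiv), 25 → 45 °C, same flask
Reagents that add atoms: dibromomethane, BrCBr
Why: Proposed new method: the sodium enolate of the β-keto ester, reacting through its exocyclic ketone enolate (a favoured 5-exo-tet, enolexo alkylation), opens the tethered epoxide at the non-benzylic carbon with clean inversion while the benzylic C–O bond stays intact, which converts the trans-epoxide into the 4,5-cis relationship of the oxolane; proton shift and the second equivalent of NaH give an alkoxide/stabilised-enolate dianion whose harder, more basic alkoxide takes CH2Br2 first, and the very reactive bromomethyl ether 7 is captured by the neighbouring enolate carbon (5-exo-tet), a closure that can only give the cis-fused bicycle; the closest known reaction types are the alkylation of acetoacetate or malonate enolates by epoxides, methylene-acetal formation from dialkoxides and CH2Br2, and the enolate-onto-oxocarbenium closure of donor–acceptor cyclopropane/aldehyde (3+2) annulations.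

Step 5
Reactants: 8 (3aR,4R,6aR)-6a-(3,4,5-trimethoxybenzoyl)-4-(3,4,5-trimethoxyphenyl)tetrahydro-1H,3H-furo[3,4-c]furan-1-one
Product: 11 [(3S,4R,5R)-4-(hydroxymethyl)-5-(3,4,5-trimethoxyphenyl)oxolan-3-yl](3,4,5-trimethoxyphenyl)methanone (target), via hydroxy keto acid 9 (not isolated), via all-cis ketone 10 (not isolated)
Conditions: LiOH (2.5 equiv), THF/H2O 3:1, 0 °C → rt; AcOH to pH 4–5, 45 °C; extract, then DBU (0.2 equiv), THF, rt
Reagents that add atoms: none
Why: Ketonic cleavage of a β-keto ester (saponification of the more electrophilic lactone carbonyl, then β-keto acid decarboxylation) frees the CH2OH and gives an enol that protonates kinetically to all-cis 10, and DBU equilibrates C3 through the enolate to the much less crowded 3,4-trans ketone, while β-elimination of the ring oxygen is the reverse of a 5-endo-trig closure and is therefore slow, and C4 and C5 are not acidic.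

## Compound list
1 | methyl (E)-3-(3,4,5-trimethoxyphenyl)prop-2-enoate | COC(=O)/C=C/c1cc(OC)c(OC)c(OC)c1 | starting material
2 | (E)-3-(3,4,5-trimethoxyphenyl)prop-2-en-1-ol | OC/C=C/c1cc(OC)c(OC)c(OC)c1 | intermediate
3 | [(2S,3S)-3-(3,4,5-trimethoxyphenyl)oxiran-2-yl]methanol | OC[C@@H]1O[C@H]1c1cc(OC)c(OC)c(OC)c1 | intermediate
4 | ethyl 3-oxo-3-(3,4,5-trimethoxyphenyl)propanoate | CCOC(=O)CC(=O)c1cc(OC)c(OC)c(OC)c1 | starting material
5 | [(2S,3S)-3-(3,4,5-trimethoxyphenyl)oxiran-2-yl]methyl 3-oxo-3-(3,4,5-trimethoxyphenyl)propanoate | COc1cc(cc(OC)c1OC)C(=O)CC(=O)OC[C@@H]2O[C@H]2c3cc(OC)c(OC)c(OC)c3 | intermediate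
6 | (3S,4R)-4-[(R)-hydroxy(3,4,5-trimethoxyphenyl)methyl]-3-(3,4,5-trimethoxybenzoyl)oxolan-2-one (present as its sodium salts; C3 is labile) | O=C1OC[C@H]([C@@H](O)c2cc(OC)c(OC)c(OC)c2)[C@H]1C(=O)c3cc(OC)c(OC)c(OC)c3 | intermediate (not isolated)
7 | (3S,4R)-4-[(R)-(bromomethoxy)(3,4,5-trimethoxyphenyl)methyl]-3-(3,4,5-trimethoxybenzoyl)oxolan-2-one (present as its sodium enolate) | O=C1OC[C@H]([C@@H](OCBr)c2cc(OC)c(OC)c(OC)c2)[C@H]1C(=O)c3cc(OC)c(OC)c(OC)c3 | intermediate (not isolated)
8 | (3aR,4R,6aR)-6a-(3,4,5-trimethoxybenzoyl)-4-(3,4,5-trimethoxyphenyl)tetrahydro-1H,3H-furo[3,4-c]furan-1-one | O=C1OC[C@@H]2[C@H](c3cc(OC)c(OC)c(OC)c3)OC[C@]12C(=O)c4cc(OC)c(OC)c(OC)c4 | intermediate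
9 | (3R,4R,5R)-4-(hydroxymethyl)-3-(3,4,5-trimethoxybenzoyl)-5-(3,4,5-trimethoxyphenyl)oxolane-3-carboxylic acid | OC[C@@H]1[C@H](c2cc(OC)c(OC)c(OC)c2)OC[C@@]1(C(O)=O)C(=O)c3cc(OC)c(OC)c(OC)c3 | intermediate (not isolated)
10 | [(3R,4R,5R)-4-(hydroxymethyl)-5-(3,4,5-trimethoxyphenyl)oxolan-3-yl](3,4,5-trimethoxyphenyl)methanone | COc1cc(C(=O)[C@H]2CO[C@@H](c3cc(OC)c(OC)c(OC)c3)[C@H]2CO)cc(OC)c1OC | intermediate (not isolated)
11 | [(3S,4R,5R)-4-(hydroxymethyl)-5-(3,4,5-trimethoxyphenyl)oxolan-3-yl](3,4,5-trimethoxyphenyl)methanone | COc1cc(C(=O)[C@@H]2CO[C@@H](c3cc(OC)c(OC)c(OC)c3)[C@H]2CO)cc(OC)c1OC | target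

## Totals and risks
Total step count: 5. Longest linear sequence: 5.

**Most likely to fail: step 4.**
- Possible failures are 6-endo attack at the benzylic epoxide carbon, a sluggish opening, or C-alkylation by CH2Br2 before O-alkylation, which would give the non-cyclisable diastereomer.
- The fallback sets out from 2 and 4 and replaces the epoxide logic by a donor–acceptor cyclopropane.
- DMAP-catalysed transesterification gives the cinnamyl β-keto ester F1, and diazo transfer (p-ABSA, Et3N, MeCN) gives the diazo ester F2.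
- Asymmetric intramolecular cyclopropanation with the divalent cobalt metalloradical catalyst [Co(3,5-DitBu-ChenPhyrin)] then closes the cyclopropane and the lactone together to give the aroyl cyclopropane lactone F3. The ligand antipode is chosen to give the (1S,5R,6S) product.
- Sn(OTf)2-catalysed (3+2) annulation of F3 with paraformaldehyde follows. The formaldehyde oxygen attacks the benzylic carbon with inversion and the enolate closes onto the oxocarbenium ion. This comes back to the route at 8 with the same 4,5-cis relationship.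

**Second: step 5.**
- Hydroxide may attack the aryl ketone (retro-Claisen loss of the aroyl group), or acid 9 may relactonise faster than it decarboxylates.
- The fallback sets out from 8 and makes the deacylation deliberate. NaOMe (cat.) in MeOH gives the endo-aryl bicyclic lactone F4.
- One equivalent of 3,4,5-trimethoxyphenyllithium F5 (from 5-bromo-1,2,3-trimethoxybenzene and n-BuLi, THF, −78 °C) is added to the lactone carbonyl. The lithium hemiketal alkoxide resists a second addition at −78 °C.
- Work-up comes back to the route at 10, which the DBU equilibration converts into 11.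

**Third: step 3.**
- At 110 °C DMAP may open the aryl epoxide or trigger premature cyclisation.
- The fallback sets out from 3 and changes the acyl donor. The acyl Meldrum's acid F6 is made from 3,4,5-trimethoxybenzoyl chloride and Meldrum's acid (pyridine, CH2Cl2, 0 °C).
- F6 is warmed with 3 in THF or toluene at 70–80 °C without any base, so that the aroylketene it releases is trapped by the primary alcohol. This comes back to the route at 5.

## Further compounds
F1 | step 4 | (E)-3-(3,4,5-trimethoxyphenyl)prop-2-en-1-yl 3-oxo-3-(3,4,5-trimethoxyphenyl)propanoate | COc1cc(cc(OC)c1OC)C(=O)CC(=O)OC/C=C/c2cc(OC)c(OC)c(OC)c2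
F2 | step 4 | (E)-3-(3,4,5-trimethoxyphenyl)prop-2-en-1-yl 2-diazo-3-oxo-3-(3,4,5-trimethoxyphenyl)propanoate | COc1cc(cc(OC)c1OC)C(=O)C(=[N+]=[N-])C(=O)OC/C=C/c2cc(OC)c(OC)c(OC)c2
F3 | step 4 | (1S,5R,6S)-1-(3,4,5-trimethoxybenzoyl)-6-(3,4,5-trimethoxyphenyl)-3-oxabicyclo[3.1.0]hexan-2-one | O=C1OC[C@@H]2[C@@H](c3cc(OC)c(OC)c(OC)c3)[C@]12C(=O)c4cc(OC)c(OC)c(OC)c4
F4 | step 5 | (3aR,4R,6aR)-4-(3,4,5-trimethoxyphenyl)tetrahydro-1H,3H-furo[3,4-c]furan-1-one | O=C1OC[C@@H]2[C@H](c3cc(OC)c(OC)c(OC)c3)OC[C@H]12
F5 | step 5 | 3,4,5-trimethoxyphenyllithium | [Li]c1cc(OC)c(OC)c(OC)c1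
F6 | step 3 | 5-[hydroxy(3,4,5-trimethoxyphenyl)methylidene]-2,2-dimethyl-1,3-dioxane-4,6-dione | CC1(C)OC(=O)C(=C(O)c2cc(OC)c(OC)c(OC)c2)C(=O)O1
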